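Ring A is built, not bought: its bonds C1′–C2′, C5′–C6′ and C2′–C3′ are traced back to a vinylketene and methoxyacetylene. In one photochemical operation a Wolff shift, a [2+2] addition, a 4π opening and a 6π closure build ring A on the preformed pyran ring. The step exploits the 2′,4′,6′-oxygen pattern: the ketene carbon becomes C2′–OH, the alkyne C–O carbon becomes C6′–OMe, the enol-ether carbon becomes C4′ on pyran O1, C3′ keeps pyran C4, and C1′ is left as CH for acetylation. The precursor is 2-diazo-1-(6,6-dimethyl-5,6-dihydro-4H-pyran-2-yl)ethanone plus methoxyacetylene; dehydrogenation and aldol condensation finish the route.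

Key step: step 5

Remark: chalcone locants C1′, C2′, C3′, C4′, C5′, C6′ of ring A correspond to chroman/chromene atoms C6, C5, C4a, C8a, C8, C7; the chroman is dehydrogenated before the enone is built, because DDQ can cyclise 2′-hydroxychalcones oxidatively.

Step 1
Reactants: 1 acrolein; 2 2-methylpropene
Product: 3 2,2-dimethyl-3,4-dihydro-2H-pyran
Conditions: 2 (3 equiv), hydroquinone (cat.), neat, steel autoclave, ca. 200 °C
Reagents that add atoms: none
Why: Thermal inverse-electron-demand hetero-Diels–Alder reaction with acrolein as the 1-oxadiene; the alkene CH2 bonds to the β-carbon of acrolein and the disubstituted carbon to oxygen, which places both methyl groups next to the ring oxygen, and no stereocentre is formed.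

Step 2
Reactants: 3 2,2-dimethyl-3,4-dihydro-2H-pyran
Product: 6 1-(6,6-dimethyl-5,6-dihydro-4H-pyran-2-yl)ethanone, via 6-lithio-2,2-dimethyl-3,4-dihydro-2H-pyran 4 (not isolated), via lithium hemiaminal adduct 5 (not isolated)
Conditions: t-BuLi, THF–pentane, −78 → 0 °C; then MeC(O)N(OMe)Me, −78 °C → rt; aq NH4Cl
Reagents that add atoms: N-methoxy-N-methylacetamide, CC(=O)N(C)OC
Why: α-Lithiation of a cyclic enol ether at its oxygen-bearing sp2 carbon followed by Weinreb ketone synthesis; adduct 5 is held as a lithium chelate until work-up, so the vinyllithium should add only once.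

Step 3
Reactants: 6 1-(6,6-dimethyl-5,6-dihydro-4H-pyran-2-yl)ethanone
Product: 8 2-diazo-1-(6,6-dimethyl-5,6-dihydro-4H-pyran-2-yl)ethanone, via trifluoroacetyl diketone 7 (not isolated)
Conditions: LiN(SiMe3)2, THF, −78 °C; CF3CO2CH2CF3; cold 5% aq HCl work-up; then MsN3, Et3N, H2O (1 equiv), MeCN, rt
Reagents that add atoms: methanesulfonyl azide, CS(=O)(=O)N=[N+]=[N-]
Why: Detrifluoroacetylative diazo transfer: Claisen trifluoroacetylation of the kinetic methyl enolate activates the ketone, and Regitz-type diazo transfer then passes the trifluoroacetyl group to the sulfonamide; this is the standard entry to α′-diazo enones, which direct diazo transfer does not give.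

Step 4
Reactants: 9 chloroacetaldehyde dimethyl acetal
Product: 11 methoxyacetylene, via sodium methoxyacetylide 10 (not isolated)
Conditions: NaNH2 (3 equiv), NH3 (l), −33 °C; evaporate NH3; then cold saturated aq NaCl, −70 → 20 °C, distil into a −78 °C trap
Reagents that add atoms: none
Why: Twofold base-induced β-elimination (methanol, then HCl) from the α-chloroacetal, the classical preparation of alkoxyacetylenes; the third equivalent of NaNH2 holds the product as the involatile acetylide 10 until water releases it for distillation.

Step 5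
Reactants: 8 2-diazo-1-(6,6-dimethyl-5,6-dihydro-4H-pyran-2-yl)ethanone; 11 methoxyacetylene
Product: 16 5-hydroxy-7-methoxy-2,2-dimethylchroman, via vinylketene 12 (not isolated), via 4-vinylcyclobutenone 13 (not isolated), via dienylketene 14 (not isolated), via cyclohexadienone 15 (not isolated)
Conditions: hν (254 nm, quartz), 11 (3 equiv), ClCH2CH2Cl, 15 °C, sealed tube; vent excess 11; then 80 °C
Reagents that add atoms: none
Why: Photolysis of 8 releases N2 with a 1,2-shift of the dihydropyranyl carbon onto the former diazo carbon (Wolff rearrangement, which also makes C4′–C5′), and the resulting vinylketene 12 is trapped by the ynol ether in a polar [2+2] cycloaddition to cyclobutenone 13, which on warming opens in a 4π electrocyclic step to dienylketene 14 and recloses to dienone 15, the keto tautomer of phenol 16. The closest known reaction type is the Danheiser benzannulation in its photochemical Wolff form, in which α,β-unsaturated α′-diazo ketones are joined to alkoxyacetylenes; here the unsaturated part is a cyclic enol ether. Ring A is closed by a thermally allowed disrotatory 6π electrocyclisation that links the former ketene carbon (C2′) to the enol-ether CH (C3′), the [2+2] step having already made C1′–C2′ and C5′–C6′. No stereocentre needs control, because the sp3 centres of 13 and 15 are formed racemic and disappear on ring opening and aromatisation. The selectivity required is the orientation of the [2+2] step, and it follows from the polarity of the partners: the unsubstituted, electron-rich alkyne carbon joins the electrophilic central ketene carbon, so that OMe lies meta to OH with C1′–H between them. The 6π closure has only one terminus available, so the three oxygens end up distinct by origin: C2′–OH from the ketene, C6′–OMe from the alkyne and C4′–O1 from the enol ether.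

Step 6
Reactants: 16 5-hydroxy-7-methoxy-2,2-dimethylchroman
Product: 18 1-(5-hydroxy-7-methoxy-2,2-dimethylchroman-6-yl)ethanone, via difluoroboron chelate 17 (not isolated)
Conditions: Ac2O, BF3·OEt2, 70 °C; then NaOAc, aq EtOH, reflux
Reagents that add atoms: acetic anhydride, CC(=O)OC(C)=O
Why: Friedel–Crafts acetylation under Fries-type equilibration; boron locks the ketone that sits next to the free hydroxyl as chelate 17, so acylation should end at C6 (C1′, between OH and OMe) and not at C8, which has no neighbouring hydroxyl, and mild hydrolysis frees the hydrogen-bonded ketone.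

Step 7
Reactants: 18 1-(5-hydroxy-7-methoxy-2,2-dimethylchroman-6-yl)ethanone
Product: 19 1-(5-hydroxy-7-methoxy-2,2-dimethyl-2H-chromen-6-yl)ethanone
Conditions: DDQ (1.2 equiv), 1,4-dioxane, reflux
Reagents that add atoms: none
Why: DDQ dehydrogenation of a 2,2-dimethylchroman to the 2H-chromene: hydride loss from benzylic C4 gives a cation stabilised by O1, the C5 oxygen and the C7 methoxy group, proton loss from C3 follows, and the quaternary C2 rules out further oxidation.

Step 8
Reactants: 19 1-(5-hydroxy-7-methoxy-2,2-dimethyl-2H-chromen-6-yl)ethanone; 20 4-methoxybenzaldehyde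
Product: 22 (E)-1-(5-hydroxy-7-methoxy-2,2-dimethyl-2H-chromen-6-yl)-3-(4-methoxyphenyl)prop-2-en-1-one, via aldol adduct 21 (not isolated)
Conditions: KOH (50% aq), EtOH, rt
Reagents that add atoms: none
Why: Claisen–Schmidt condensation: the methyl ketone enolate adds to the non-enolisable aldehyde, and E1cB dehydration of racemic aldol 21 gives the conjugated enone as the thermodynamically favoured E isomer; the chromene and both methyl ethers are inert to base.

Compound list
1 | acrolein (prop-2-enal) | C=CC=O | starting material
2 | 2-methylpropene | CC(C)=C | starting material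
3 | 2,2-dimethyl-3,4-dihydro-2H-pyran | CC1(C)CCC=CO1 | intermediate
4 | 6-lithio-2,2-dimethyl-3,4-dihydro-2H-pyran | [Li]C1=CCCC(C)(C)O1 | intermediate
5 | lithium 1-(6,6-dimethyl-5,6-dihydro-4H-pyran-2-yl)-1-[methoxy(methyl)amino]ethanolate (racemic) | CC(O[Li])(N(C)OC)C1=CCCC(C)(C)O1 | intermediate
6 | 1-(6,6-dimethyl-5,6-dihydro-4H-pyran-2-yl)ethanone | CC(=O)C1=CCCC(C)(C)O1 | intermediate
7 | 1-(6,6-dimethyl-5,6-dihydro-4H-pyran-2-yl)-4,4,4-trifluorobutane-1,3-dione | O=C(CC(=O)C(F)(F)F)C1=CCCC(C)(C)O1 | intermediate
8 | 2-diazo-1-(6,6-dimethyl-5,6-dihydro-4H-pyran-2-yl)ethanone | CC1(C)CCC=C(O1)C(=O)C=[N+]=[N-] | intermediate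
9 | chloroacetaldehyde dimethyl acetal (2-chloro-1,1-dimethoxyethane) | COC(CCl)OC | starting material
10 | sodium methoxyacetylide | [Na+].[C-]#COC | intermediate
11 | methoxyacetylene | COC#C | intermediate
12 | 2-(6,6-dimethyl-5,6-dihydro-4H-pyran-2-yl)ethenone (vinylketene) | CC1(C)CCC=C(O1)C=C=O | intermediate
13 | 4-(6,6-dimethyl-5,6-dihydro-4H-pyran-2-yl)-3-methoxycyclobut-2-en-1-one (racemic) | COC1=CC(=O)C1C2=CCCC(C)(C)O2 | intermediate
14 | (3E)-4-(6,6-dimethyl-5,6-dihydro-4H-pyran-2-yl)-3-methoxybuta-1,3-dien-1-one (ketene arm cis to the pyranyl group) | O=C=C/C(OC)=C\C1=CCCC(C)(C)O1 | intermediate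
15 | 7-methoxy-2,2-dimethyl-2,3,4,4a-tetrahydro-5H-chromen-5-one (racemic) | COC1=CC(=O)C2CCC(C)(C)OC2=C1 | intermediate
16 | 5-hydroxy-7-methoxy-2,2-dimethylchroman | COc1cc(O)c2CCC(C)(C)Oc2c1 | intermediate
17 | difluoroboron chelate of 18 (BF2 bridging the C5 phenolate oxygen and the acetyl oxygen) | CC1=[O+][B-](F)(F)Oc2c1c(OC)cc1OC(C)(C)CCc21 | intermediate
18 | 1-(5-hydroxy-7-methoxy-2,2-dimethylchroman-6-yl)ethanone | CC(=O)c1c(OC)cc2OC(C)(C)CCc2c1O | intermediate
19 | 1-(5-hydroxy-7-methoxy-2,2-dimethyl-2H-chromen-6-yl)ethanone | CC(=O)c1c(OC)cc2OC(C)(C)C=Cc2c1O | intermediate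
20 | 4-methoxybenzaldehyde | COc1ccc(C=O)cc1 | starting material
21 | 3-hydroxy-1-(5-hydroxy-7-methoxy-2,2-dimethyl-2H-chromen-6-yl)-3-(4-methoxyphenyl)propan-1-one (racemic) | COc1ccc(C(O)CC(=O)c2c(OC)cc3OC(C)(C)C=Cc3c2O)cc1 | intermediate
22 | (E)-1-(5-hydroxy-7-methoxy-2,2-dimethyl-2H-chromen-6-yl)-3-(4-methoxyphenyl)prop-2-en-1-one | COc1ccc(/C=C/C(=O)c2c(OC)cc3c(c2O)C=CC(C)(C)O3)cc1 | target

Total step count: 8. Longest linear sequence: 7 steps (steps 1, 2, 3, 5, 6, 7, 8); step 4 is a one-step side branch.

Steps most likely to fail

Step 5. The photogenerated ketene may be lost to dimerisation or to O-acylation of phenol already formed, the volatile ynol ether may escape or polymerise, and carbene side reactions may outrun the 1,2-shift. The fallback gives up the benzannulation and takes ring A from a bought phloroacetophenone. It sets out from 4-methoxybenzaldehyde 20: Claisen–Schmidt condensation with commercial 1-(2,4-dihydroxy-6-methoxyphenyl)ethanone (KOH, aq EtOH, rt) would give (E)-1-(2,4-dihydroxy-6-methoxyphenyl)-3-(4-methoxyphenyl)prop-2-en-1-one F1. Chromenylation with 3-methylbut-2-enal (ethylenediammonium diacetate cat., xylene, reflux) should then proceed by Knoevenagel condensation at C3′, the carbon between the two hydroxyls, followed by oxa-6π electrocyclisation onto the 4′-oxygen. The fallback comes back to the route at 22.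

Step 6. Site selectivity between the two ring positions that are each flanked by two oxygens (C6 and C8) may be imperfect, or the reaction may stall at the O-acetate. The fallback replaces thermodynamic chelation control by directed metalation. It sets out from 16: MOMCl and i-Pr2NEt in CH2Cl2 would give 7-methoxy-5-(methoxymethoxy)-2,2-dimethylchroman F2. n-BuLi/TMEDA in THF at 0 °C should lithiate the carbon between OMOM and OMe to give [7-methoxy-5-(methoxymethoxy)-2,2-dimethylchroman-6-yl]lithium F3. With N-methoxy-N-methylacetamide this passes through lithium hemiaminal adduct F4 to 1-[7-methoxy-5-(methoxymethoxy)-2,2-dimethylchroman-6-yl]ethanone F5. HCl in MeOH at rt would remove the MOM group, and the fallback comes back at 18.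

Step 1. Thermal self-dimerisation and polymerisation of acrolein may outrun cycloaddition to an unactivated alkene, leaving low conversion. The fallback builds the dihydropyran by ionic chemistry at ambient pressure. It sets out from acrolein 1: HBr addition and acetalisation with propane-1,3-diol (TsOH cat.) would give 2-(2-bromoethyl)-1,3-dioxane F6. Mg in THF gives [2-(1,3-dioxan-2-yl)ethyl]magnesium bromide F7, which should open 2,2-dimethyloxirane at its CH2 group (CuI cat., THF, −30 °C) to 5-(1,3-dioxan-2-yl)-2-methylpentan-2-ol F8. Aqueous HCl in THF would hydrolyse the acetal to the lactol 6,6-dimethyltetrahydro-2H-pyran-2-ol F9, and dehydration with MsCl/Et3N (CH2Cl2, 0 °C → reflux) comes back at 3.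

Further compounds
F1 | step 5 | (E)-1-(2,4-dihydroxy-6-methoxyphenyl)-3-(4-methoxyphenyl)prop-2-en-1-one | COc1ccc(/C=C/C(=O)c2c(O)cc(O)cc2OC)cc1
F2 | step 6 | 7-methoxy-5-(methoxymethoxy)-2,2-dimethylchroman | COCOc1cc(OC)cc2OC(C)(C)CCc12
F3 | step 6 | [7-methoxy-5-(methoxymethoxy)-2,2-dimethylchroman-6-yl]lithium | [Li]c1c(OC)cc2OC(C)(C)CCc2c1OCOC
F4 | step 6 | lithium 1-[7-methoxy-5-(methoxymethoxy)-2,2-dimethylchroman-6-yl]-1-[methoxy(methyl)amino]ethanolate (racemic) | CC(O[Li])(N(C)OC)c1c(OC)cc2OC(C)(C)CCc2c1OCOC
F5 | step 6 | 1-[7-methoxy-5-(methoxymethoxy)-2,2-dimethylchroman-6-yl]ethanone | CC(=O)c1c(OC)cc2OC(C)(C)CCc2c1OCOC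
F6 | step 1 | 2-(2-bromoethyl)-1,3-dioxane | BrCCC1OCCCO1
F7 | step 1 | [2-(1,3-dioxan-2-yl)ethyl]magnesium bromide | Br[Mg]CCC1OCCCO1
F8 | step 1 | 5-(1,3-dioxan-2-yl)-2-methylpentan-2-ol | CC(C)(O)CCCC1OCCCO1
F9 | step 1 | 6,6-dimethyltetrahydro-2H-pyran-2-ol (racemic) | CC1(C)CCCC(O)O1
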